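Configuration read from the SMILES: all four carbinol centres are R. Assumption: a one-pot sequence without isolation counts as one step.

## Retrosynthetic overview
1. The last step is hydrogenolysis of six benzyl ethers. Before it, the terminal orsellinoyl–O bond (A–B) is cut to give di-O-benzylorsellinic acid and a B–C–D–E alcohol.
2. The key cut is the central aryl ester (C–D). It gives a B–C benzoic acid and a D–E alcohol of nearly equal size, and both are made from one common ester.
3. The carboxyl of ring C is introduced only after its side-chain OH is acylated (Vilsmeier–Haack, then Pinnick). The hydroxy acid therefore never exists and cannot close to the isochromanone.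
4. The common ester comes from the arylpropanol (aryllithium + (R)-propylene oxide; the aryl bromide from 3-bromophenol by meta C–H borylation/oxidation) and O-silyl (R)-3-hydroxybutanoic acid.
5. Rings: only arene A is built, from two methyl acetoacetates by Claisen condensation and then aldol aromatisation. Arenes C and E come from 3-bromophenol, and no other ring is formed.

## Route

Step 1
Reactants: 1 3-bromophenol
Product: 2 (3-bromophenoxy)(tert-butyl)dimethylsilane
Conditions: TBSCl (1.1 equiv), imidazole (2 equiv), DMF, rt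
Reagents that add atoms: TBSCl, CC(C)(C)[Si](C)(C)Cl
Why: This imidazole-promoted O-silylation masks the acidic OH with a group that has no borylatable aryl C–H (unlike benzyl) and that blocks both of its ortho positions.

Step 2
Reactants: 2 (3-bromophenoxy)(tert-butyl)dimethylsilane
Product: 4 3-bromo-5-[(tert-butyldimethylsilyl)oxy]phenol, via aryl pinacol boronate 3 (not isolated)
Conditions: HBpin (1.5 equiv), [Ir(OMe)(cod)]2 (1 mol %), dtbpy (2 mol %), THF, 60 °C; evaporate; Oxone (1.1 equiv), acetone/H2O, rt, 15 min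
Reagents that add atoms: pinacolborane, B1OC(C)(C)C(C)(C)O1 (Bpin of 3 only); potassium peroxymonosulfate (Oxone), [K+].[O-]S(=O)(=O)OO (phenol oxygen)
Why: Sterically controlled Ir-catalysed aromatic C–H borylation reaches only C5–H, the one C–H without an ortho substituent, tolerates C–Br, and the boronate is then oxidised in the same pot (B-to-O aryl shift) to the phenol.

Step 3
Reactants: 4 3-bromo-5-[(tert-butyldimethylsilyl)oxy]phenol
Product: 6 1,3-bis(benzyloxy)-5-bromobenzene, via monobenzyl silyl ether 5 (not isolated)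
Conditions: BnBr (2.4 equiv), K2CO3 (1.5 equiv), DMF, rt; then CsF (1.5 equiv), 50 °C
Reagents that add atoms: benzyl bromide, BrCc1ccccc1
Why: Williamson etherification of the free phenol and fluoride-triggered desilylative Williamson alkylation both end at the same symmetric dibenzyl ether, so early loss of TBS does no harm.

Step 4
Reactants: 6 1,3-bis(benzyloxy)-5-bromobenzene; 7 (R)-2-methyloxirane
Product: 9 (2R)-1-[3,5-bis(benzyloxy)phenyl]propan-2-ol, via aryllithium 8 (not isolated)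
Conditions: n-BuLi (1.05 equiv), THF, −78 °C; then 7 (1.5 equiv), BF3·OEt2 (1.3 equiv), −78 °C; H2O
Reagents that add atoms: n-BuLi, [Li]CCCC (lithium of 8 only)
Why: Br/Li exchange is followed by BF3-assisted SN2 opening of the epoxide at its unsubstituted CH2, so the C–O stereocentre of 7 is not touched and R is carried over unchanged (CIP order also unchanged).

Step 5
Reactants: 10 methyl (3R)-3-hydroxybutanoate
Product: 11 methyl (3R)-3-[(tert-butyldiphenylsilyl)oxy]butanoate
Conditions: TBDPSCl (1.1 equiv), imidazole (2 equiv), DMF, rt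
Reagents that add atoms: TBDPSCl, CC(C)(C)[Si](Cl)(c1ccccc1)c1ccccc1
Why: This O-silylation of the chiral-pool alcohol uses TBDPS because it survives POCl3/DMF, which converts TBS or TES ethers into formates.

Step 6
Reactants: 11 methyl (3R)-3-[(tert-butyldiphenylsilyl)oxy]butanoate
Product: 12 (3R)-3-[(tert-butyldiphenylsilyl)oxy]butanoic acid
Conditions: LiOH (2 equiv), THF/MeOH/H2O, 0 °C → rt; 1 M HCl
Reagents that add atoms: LiOH, [Li+].[OH-] (carboxyl oxygen)
Why: Mild BAc2 saponification works here because silyloxide is a poor leaving group, so E1cB to crotonate does not compete and the stereocentre is not involved.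

Step 7
Reactants: 9 (2R)-1-[3,5-bis(benzyloxy)phenyl]propan-2-ol; 12 (3R)-3-[(tert-butyldiphenylsilyl)oxy]butanoic acid
Product: 13 (2R)-1-[3,5-bis(benzyloxy)phenyl]propan-2-yl (3R)-3-[(tert-butyldiphenylsilyl)oxy]butanoate
Conditions: DCC (1.2 equiv), DMAP (0.1 equiv), CH2Cl2, 0 °C → rt
Reagents that add atoms: none
Why: Steglich esterification of an unhindered aliphatic acid forms the acyl–O bond, so both stereocentres are retained.

Step 8
Reactants: 13 (2R)-1-[3,5-bis(benzyloxy)phenyl]propan-2-yl (3R)-3-[(tert-butyldiphenylsilyl)oxy]butanoate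
Product: 14 (2R)-1-[3,5-bis(benzyloxy)phenyl]propan-2-yl (3R)-3-hydroxybutanoate
Conditions: HF·pyridine (excess), THF/pyridine, 0 °C → rt (PE flask)
Reagents that add atoms: none
Why: Fluoride-driven Si–O cleavage in a weakly acidic medium frees the β-hydroxy ester without the elimination or retro-aldol that basic TBAF could cause.

Step 9
Reactants: 13 (2R)-1-[3,5-bis(benzyloxy)phenyl]propan-2-yl (3R)-3-[(tert-butyldiphenylsilyl)oxy]butanoate
Product: 16 (2R)-1-[3,5-bis(benzyloxy)-2-formylphenyl]propan-2-yl (3R)-3-[(tert-butyldiphenylsilyl)oxy]butanoate, via aryl iminium chloride 15 (not isolated)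
Conditions: POCl3 (2 equiv), DMF, 0 → 40 °C; then aq. NaOAc, rt
Reagents that add atoms: DMF, CN(C)C=O (formyl carbon; Me2N=CH of 15); POCl3, O=P(Cl)(Cl)Cl (chloride of 15 only); water, O (aldehyde oxygen)
Why: Vilsmeier–Haack formylation of the 3,5-dialkoxyalkylbenzene goes para to one OBn and ortho to the other (C2 and C6 are equivalent) rather than between the two OBn groups, and the ester, TBDPS and benzyl ethers tolerate the reagent.

Step 10
Reactants: 16 (2R)-1-[3,5-bis(benzyloxy)-2-formylphenyl]propan-2-yl (3R)-3-[(tert-butyldiphenylsilyl)oxy]butanoate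
Product: 17 2,4-bis(benzyloxy)-6-[(2R)-2-{[(3R)-3-[(tert-butyldiphenylsilyl)oxy]butanoyl]oxy}propyl]benzoic acid
Conditions: NaClO2 (3 equiv), NaH2PO4 (3 equiv), 2-methyl-2-butene (20 equiv), t-BuOH/THF/H2O, rt
Reagents that add atoms: sodium chlorite, [Na+].[O-]Cl=O
Why: Pinnick oxidation takes the hindered aldehyde to the acid under near-neutral conditions, and the alkene traps HOCl before it can chlorinate the electron-rich ring.

Step 11
Reactants: 17 2,4-bis(benzyloxy)-6-[(2R)-2-{[(3R)-3-[(tert-butyldiphenylsilyl)oxy]butanoyl]oxy}propyl]benzoic acid; 14 (2R)-1-[3,5-bis(benzyloxy)phenyl]propan-2-yl (3R)-3-hydroxybutanoate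
Product: 19 (2R)-4-{[(2R)-1-[3,5-bis(benzyloxy)phenyl]propan-2-yl]oxy}-4-oxobutan-2-yl 2,4-bis(benzyloxy)-6-[(2R)-2-{[(3R)-3-[(tert-butyldiphenylsilyl)oxy]butanoyl]oxy}propyl]benzoate, via acid chloride 18 (not isolated)
Conditions: (COCl)2 (1.5 equiv), cat. DMF, CH2Cl2, 0 °C → rt, evaporate; then 14 (1.2 equiv), Et3N (2 equiv), DMAP (0.5 equiv), CH2Cl2, 0 °C → rt
Reagents that add atoms: oxalyl chloride, O=C(Cl)C(=O)Cl (chlorine of 18 only)
Why: DMAP-catalysed acylation by the acid chloride, the usual answer to di-ortho-substituted benzoic acids, joins the two halves at the acyl–O bond, so the R carbinol of 14 is retained and Et3N is too weak to cause E1cB.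

Step 12
Reactants: 19 silyl-protected B–C–D–E tetraester
Product: 20 (2R)-4-{[(2R)-1-[3,5-bis(benzyloxy)phenyl]propan-2-yl]oxy}-4-oxobutan-2-yl 2,4-bis(benzyloxy)-6-[(2R)-2-{[(3R)-3-hydroxybutanoyl]oxy}propyl]benzoate
Conditions: HF·pyridine (excess), THF/pyridine, 0 °C → rt (PE flask)
Reagents that add atoms: none
Why: This is the same buffered fluoride desilylation as in step 8, and the three esters and four benzyl ethers are inert to it.

Step 13
Reactants: 21 methyl acetoacetate (2 equiv)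
Product: 23 methyl 2,4-dihydroxy-6-methylbenzoate (methyl orsellinate), via methyl 3,5,7-trioxooctanoate 22 (not isolated)
Conditions: NaH (1.1 equiv), THF, 0 °C; n-BuLi (0.95 equiv), −78 °C → reflux, 24 h; aq. HCl, rt
Reagents that add atoms: none
Why: The γ-carbon of the Weiler dianion attacks the ester of a second acetoacetate (Claisen self-condensation), and the triketo ester closes C2 onto C7 (intramolecular aldol, dehydration, enolisation) to form arene A.

Step 14
Reactants: 23 methyl 2,4-dihydroxy-6-methylbenzoate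
Product: 24 methyl 2,4-bis(benzyloxy)-6-methylbenzoate
Conditions: BnBr (2.5 equiv), K2CO3 (3 equiv), DMF, 70 °C
Reagents that add atoms: benzyl bromide, BrCc1ccccc1
Why: This is a double Williamson etherification, and heating is needed to alkylate the hydrogen-bonded 2-OH as well.

Step 15
Reactants: 24 methyl 2,4-bis(benzyloxy)-6-methylbenzoate
Product: 25 2,4-bis(benzyloxy)-6-methylbenzoic acid
Conditions: KOH (10 equiv), DMSO/H2O, 100 °C; aq. HCl
Reagents that add atoms: KOH, [K+].[OH-] (carboxyl oxygen)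
Why: Forcing saponification overcomes the di-ortho hindrance, and with both phenols capped the acid does not decarboxylate.

Step 16
Reactants: 25 2,4-bis(benzyloxy)-6-methylbenzoic acid; 20 B–C–D–E alcohol
Product: 27 hexa-O-benzylhansforester A (the target carrying all six phenols as benzyl ethers), via acid chloride 26 (not isolated)
Conditions: 25 (2.5 equiv), (COCl)2, cat. DMF, CH2Cl2, 0 °C → rt, evaporate; then 20, Et3N (4 equiv), DMAP (1 equiv), CH2Cl2, 0 °C → rt
Reagents that add atoms: oxalyl chloride, O=C(Cl)C(=O)Cl (chlorine of 26 only)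
Why: This is the same DMAP-catalysed acid chloride esterification, helped by the smaller ortho methyl and an excess of the cheap acyl donor, and acyl–O bond formation keeps the R centre of unit B.

Step 17
Reactants: 27 hexa-O-benzylhansforester A
Product: 28 hansforester A
Conditions: H2 (1 atm), 10 % Pd/C, EtOAc/EtOH, rt
Reagents that add atoms: none
Why: Catalytic hydrogenolysis removes all six aryl benzyl ethers under neutral conditions, and the four esters are alkyl and homobenzylic (not benzylic), so they and the stereocentres survive.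

## Compound list
1 | 3-bromophenol | Oc1cccc(Br)c1 | starting material
2 | (3-bromophenoxy)(tert-butyl)dimethylsilane | CC(C)(C)[Si](C)(C)Oc1cccc(Br)c1 | intermediate
3 | [3-bromo-5-(4,4,5,5-tetramethyl-1,3,2-dioxaborolan-2-yl)phenoxy](tert-butyl)dimethylsilane (not isolated) | CC(C)(C)[Si](C)(C)Oc1cc(Br)cc(B2OC(C)(C)C(C)(C)O2)c1 | intermediate
4 | 3-bromo-5-[(tert-butyldimethylsilyl)oxy]phenol | CC(C)(C)[Si](C)(C)Oc1cc(O)cc(Br)c1 | intermediate
5 | [3-(benzyloxy)-5-bromophenoxy](tert-butyl)dimethylsilane (not isolated) | CC(C)(C)[Si](C)(C)Oc1cc(Br)cc(OCc2ccccc2)c1 | intermediate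
6 | 1,3-bis(benzyloxy)-5-bromobenzene | Brc1cc(OCc2ccccc2)cc(OCc2ccccc2)c1 | intermediate
7 | (R)-2-methyloxirane ((R)-propylene oxide) | C[C@@H]1CO1 | starting material
8 | [3,5-bis(benzyloxy)phenyl]lithium (not isolated) | [Li]c1cc(OCc2ccccc2)cc(OCc2ccccc2)c1 | intermediate
9 | (2R)-1-[3,5-bis(benzyloxy)phenyl]propan-2-ol | C[C@@H](O)Cc1cc(OCc2ccccc2)cc(OCc2ccccc2)c1 | intermediate
10 | methyl (3R)-3-hydroxybutanoate | C[C@@H](O)CC(=O)OC | starting material
11 | methyl (3R)-3-[(tert-butyldiphenylsilyl)oxy]butanoate | C[C@@H](O[Si](c1ccccc1)(c1ccccc1)C(C)(C)C)CC(=O)OC | intermediate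
12 | (3R)-3-[(tert-butyldiphenylsilyl)oxy]butanoic acid | C[C@@H](O[Si](c1ccccc1)(c1ccccc1)C(C)(C)C)CC(=O)O | intermediate
13 | (2R)-1-[3,5-bis(benzyloxy)phenyl]propan-2-yl (3R)-3-[(tert-butyldiphenylsilyl)oxy]butanoate | C[C@@H](O[Si](c1ccccc1)(c1ccccc1)C(C)(C)C)CC(=O)O[C@H](C)Cc1cc(OCc2ccccc2)cc(OCc2ccccc2)c1 | intermediate
14 | (2R)-1-[3,5-bis(benzyloxy)phenyl]propan-2-yl (3R)-3-hydroxybutanoate | C[C@@H](O)CC(=O)O[C@H](C)Cc1cc(OCc2ccccc2)cc(OCc2ccccc2)c1 | intermediate
15 | N,N-dimethyliminium chloride of aldehyde 16 (not isolated) | C[C@@H](O[Si](c1ccccc1)(c1ccccc1)C(C)(C)C)CC(=O)O[C@H](C)Cc1cc(OCc2ccccc2)cc(OCc2ccccc2)c1C=[N+](C)C.[Cl-] | intermediate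
16 | (2R)-1-[3,5-bis(benzyloxy)-2-formylphenyl]propan-2-yl (3R)-3-[(tert-butyldiphenylsilyl)oxy]butanoate | C[C@@H](O[Si](c1ccccc1)(c1ccccc1)C(C)(C)C)CC(=O)O[C@H](C)Cc1cc(OCc2ccccc2)cc(OCc2ccccc2)c1C=O | intermediate
17 | 2,4-bis(benzyloxy)-6-[(2R)-2-{[(3R)-3-[(tert-butyldiphenylsilyl)oxy]butanoyl]oxy}propyl]benzoic acid | C[C@@H](O[Si](c1ccccc1)(c1ccccc1)C(C)(C)C)CC(=O)O[C@H](C)Cc1cc(OCc2ccccc2)cc(OCc2ccccc2)c1C(=O)O | intermediate
18 | 2,4-bis(benzyloxy)-6-[(2R)-2-{[(3R)-3-[(tert-butyldiphenylsilyl)oxy]butanoyl]oxy}propyl]benzoyl chloride (not isolated) | C[C@@H](O[Si](c1ccccc1)(c1ccccc1)C(C)(C)C)CC(=O)O[C@H](C)Cc1cc(OCc2ccccc2)cc(OCc2ccccc2)c1C(=O)Cl | intermediate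
19 | (2R)-4-{[(2R)-1-[3,5-bis(benzyloxy)phenyl]propan-2-yl]oxy}-4-oxobutan-2-yl 2,4-bis(benzyloxy)-6-[(2R)-2-{[(3R)-3-[(tert-butyldiphenylsilyl)oxy]butanoyl]oxy}propyl]benzoate | C[C@@H](O[Si](c1ccccc1)(c1ccccc1)C(C)(C)C)CC(=O)O[C@H](C)Cc1cc(OCc2ccccc2)cc(OCc2ccccc2)c1C(=O)O[C@H](C)CC(=O)O[C@H](C)Cc1cc(OCc2ccccc2)cc(OCc2ccccc2)c1 | intermediate
20 | (2R)-4-{[(2R)-1-[3,5-bis(benzyloxy)phenyl]propan-2-yl]oxy}-4-oxobutan-2-yl 2,4-bis(benzyloxy)-6-[(2R)-2-{[(3R)-3-hydroxybutanoyl]oxy}propyl]benzoate | C[C@@H](O)CC(=O)O[C@H](C)Cc1cc(OCc2ccccc2)cc(OCc2ccccc2)c1C(=O)O[C@H](C)CC(=O)O[C@H](C)Cc1cc(OCc2ccccc2)cc(OCc2ccccc2)c1 | intermediate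
21 | methyl acetoacetate | CC(=O)CC(=O)OC | starting material
22 | methyl 3,5,7-trioxooctanoate (not isolated) | CC(=O)CC(=O)CC(=O)CC(=O)OC | intermediate
23 | methyl 2,4-dihydroxy-6-methylbenzoate (methyl orsellinate) | Cc1cc(O)cc(O)c1C(=O)OC | intermediate
24 | methyl 2,4-bis(benzyloxy)-6-methylbenzoate | Cc1cc(OCc2ccccc2)cc(OCc2ccccc2)c1C(=O)OC | intermediate
25 | 2,4-bis(benzyloxy)-6-methylbenzoic acid | Cc1cc(OCc2ccccc2)cc(OCc2ccccc2)c1C(=O)O | intermediate
26 | 2,4-bis(benzyloxy)-6-methylbenzoyl chloride (not isolated) | Cc1cc(OCc2ccccc2)cc(OCc2ccccc2)c1C(=O)Cl | intermediate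
27 | hexa-O-benzylhansforester A | Cc1cc(OCc2ccccc2)cc(OCc2ccccc2)c1C(=O)O[C@H](C)CC(=O)O[C@H](C)Cc1cc(OCc2ccccc2)cc(OCc2ccccc2)c1C(=O)O[C@H](C)CC(=O)O[C@H](C)Cc1cc(OCc2ccccc2)cc(OCc2ccccc2)c1 | intermediate
28 | hansforester A | Cc1cc(O)cc(O)c1C(=O)O[C@H](C)CC(=O)O[C@H](C)Cc1cc(O)cc(O)c1C(=O)O[C@H](C)CC(=O)O[C@H](C)Cc1cc(O)cc(O)c1 | target

## Step count and risks
Total step count: 17.
Longest linear sequence: 11 steps (1, 2, 3, 4, 7, 9, 10, 11, 12, 16, 17), which is 11/17 ≈ 0.65 of the total.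

**Step 11 (union of 17 and 14).**
- Failure modes: the di-ortho-substituted aroyl chloride 18 may acylate the secondary β-hydroxy ester too slowly. It may then decay, for example to the isochromanone through the neighbouring ester oxygen, or the product may eliminate.
- Fallback idea: reverse the roles of the partners, so that the carboxylate of 17 is the nucleophile and the carbinol carbon is the electrophile (Mitsunobu, with inversion). This needs the 3S alcohol.
- Fallback route: it sets out from 9, which is transesterified with methyl acetoacetate 21 (cat. DMAP, toluene, reflux, MeOH distilled off). This gives (2R)-1-[3,5-bis(benzyloxy)phenyl]propan-2-yl 3-oxobutanoate F1.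
- Noyori hydrogenation of F1 (RuCl2[(S)-BINAP], H2 50 atm, EtOH/CH2Cl2, 50 °C; benzyl ethers are untouched) sets the S carbinol under catalyst control. The product is (2R)-1-[3,5-bis(benzyloxy)phenyl]propan-2-yl (3S)-3-hydroxybutanoate F2.
- F2 and 17 with PPh3 and slowly added DIAD (toluene, 0 °C, to limit crotonate formation) give the R ester by SN2 inversion. The route is rejoined at 19.

**Step 16 (capping of 20 with the orsellinoyl unit).**
- Failure mode: the hindrance problem of step 11 recurs, now on the most valuable alcohol of the route.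
- Fallback route: it sets out from 20, which Dess–Martin periodinane (CH2Cl2, rt) oxidises to (2R)-4-{[(2R)-1-[3,5-bis(benzyloxy)phenyl]propan-2-yl]oxy}-4-oxobutan-2-yl 2,4-bis(benzyloxy)-6-[(2R)-2-(3-oxobutanoyloxy)propyl]benzoate F3.
- (S)-BINAP–Ru hydrogenation of this β-keto ester gives (2R)-4-{[(2R)-1-[3,5-bis(benzyloxy)phenyl]propan-2-yl]oxy}-4-oxobutan-2-yl 2,4-bis(benzyloxy)-6-[(2R)-2-{[(3S)-3-hydroxybutanoyl]oxy}propyl]benzoate F4.
- Mitsunobu esterification of F4 with acid 25 (PPh3, DIAD, toluene, 0 °C) inverts S to R and comes back at 27.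

**Step 9 (Vilsmeier–Haack on 13).**
- Failure modes: conversion next to the branched side chain may be incomplete, or the silyl ether may be attacked by POCl3/DMF.
- Fallback idea: replace electrophilic formylation and oxidation by halogenation and carbonylation.
- Fallback route: it sets out from 13, which NIS (cat. TFA, MeCN, 0 °C) iodinates para to one OBn. This gives (2R)-1-[3,5-bis(benzyloxy)-2-iodophenyl]propan-2-yl (3R)-3-[(tert-butyldiphenylsilyl)oxy]butanoate F5.
- Pd-catalysed hydroxycarbonylation of F5 (Pd(OAc)2, Xantphos, CO 1 atm, Et3N, H2O, DMF, 70 °C) gives the acid directly. It comes back at 17 and bypasses 16.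

## Further compounds
F1 | step 11 | (2R)-1-[3,5-bis(benzyloxy)phenyl]propan-2-yl 3-oxobutanoate | CC(=O)CC(=O)O[C@H](C)Cc1cc(OCc2ccccc2)cc(OCc2ccccc2)c1
F2 | step 11 | (2R)-1-[3,5-bis(benzyloxy)phenyl]propan-2-yl (3S)-3-hydroxybutanoate | C[C@H](O)CC(=O)O[C@H](C)Cc1cc(OCc2ccccc2)cc(OCc2ccccc2)c1
F3 | step 16 | (2R)-4-{[(2R)-1-[3,5-bis(benzyloxy)phenyl]propan-2-yl]oxy}-4-oxobutan-2-yl 2,4-bis(benzyloxy)-6-[(2R)-2-(3-oxobutanoyloxy)propyl]benzoate | CC(=O)CC(=O)O[C@H](C)Cc1cc(OCc2ccccc2)cc(OCc2ccccc2)c1C(=O)O[C@H](C)CC(=O)O[C@H](C)Cc1cc(OCc2ccccc2)cc(OCc2ccccc2)c1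
F4 | step 16 | (2R)-4-{[(2R)-1-[3,5-bis(benzyloxy)phenyl]propan-2-yl]oxy}-4-oxobutan-2-yl 2,4-bis(benzyloxy)-6-[(2R)-2-{[(3S)-3-hydroxybutanoyl]oxy}propyl]benzoate | C[C@H](O)CC(=O)O[C@H](C)Cc1cc(OCc2ccccc2)cc(OCc2ccccc2)c1C(=O)O[C@H](C)CC(=O)O[C@H](C)Cc1cc(OCc2ccccc2)cc(OCc2ccccc2)c1
F5 | step 9 | (2R)-1-[3,5-bis(benzyloxy)-2-iodophenyl]propan-2-yl (3R)-3-[(tert-butyldiphenylsilyl)oxy]butanoate | C[C@@H](O[Si](c1ccccc1)(c1ccccc1)C(C)(C)C)CC(=O)O[C@H](C)Cc1cc(OCc2ccccc2)cc(OCc2ccccc2)c1I
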